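The readings come from a simulation with made-up constants, and the scatter is random.

all flasks: initiator 2.5 mM

|  | substrate | reagent | remark | time |
|---|---|---|---|---|
| green | 0.050 M | 0.035 M | run made earlier |  |
| amber | 0.050 M | 0.053 M | run made earlier |  |
| Monday's | 0.050 M (fed, over 3.00 min) | 0.0350 M | all but substrate at the start; substrate goes in evenly over 3.00 min, the run ends at 6.0 min | 6.0 min |
| Sunday's | 0.050 M | 0.0350 M (fed, over 3.00 min) | all but reagent at the start; reagent goes in evenly over 3.00 min, the run ends at 6.0 min | 6.0 min |
| Wednesday's | 0.050 M | 0.0350 M | a closed flask charged with all of it at once and left for 6.0 min | 6.0 min |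
| Friday's | 0.050 M | 0.0350 M | one stirred flow tank at steady state, fed with the mixture as stated, mean residence time 6.0 min |  |

- green (time / min: target / %): 0.417: 29.3; 1.33: 54.6; 2.00: 59.7; 3.00: 62.3; 5.00: 62.6; 6.00: 62.5
- amber (time / s: target / %): 10.0: 14.2; 15.0: 18.7; 25.0: 29.3; 40.0: 40.5; 60.0: 51.2; 80.0: 59.2

(scatter of a reading: 0.5 percentage points)

- the set-up with the highest amount of target at the outlet or at the end, in percent of the substrate put in ("none" if the first two lie within 2 percentage points) (Monday's / Sunday's / Wednesday's / Friday's / none)
- amount of target at the outlet or at the end, in percent of the substrate put in, Monday's
- amount of target at the outlet or at the end, in percent of the substrate put in, Sunday's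
- amount of target at the outlet or at the end, in percent of the substrate put in, Wednesday's
- amount of target at the outlet or at the end, in percent of the substrate put in, Friday's

- percent here means substrate units held: one ended chains B counts as two
- the stated concentrations are those of everything mixed, before any reaction; amounts are the same in each set-up
- candidate steps: initiator -> 2 initiating radical; substrate + initiating radical -> capped initiator + first chain carrier; reagent + first chain carrier -> target + second chain carrier; substrate + second chain carrier -> released group + first chain carrier; first chain carrier -> ended carrier; 2 second chain carrier -> ended chains A; 2 first chain carrier -> ended chains B; target <-> isomer of the product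
- the feed brings no volume worth counting
- the earlier runs were made in a closed, stirred flask

The closed, stirred flask of the green run carries the same charges as Wednesday's, so its readings stand for that flask, and what they show is a flat end, with target at 62.3% after 3.00 min and 62.5% after 6.00 min, a step smaller than the scatter of 0.5 percentage points. But each target takes up one reagent, the limiting reagent of this charge, so [reagent]/[substrate] allows 70.0%, and the flat end lies 7.5 points below that allowance. We treat this gap as a correction to the allowance: if the green run has turned over its reagent and target has come to balance with the isomer of the product, the gap measures the held share, the part of the reagent turned over that stands as target, here a reading of 89.3%. So we commit to about 62.5% for Wednesday's, while for the fed flasks and the tank the held share needs the reagent turned over, of which we have no reading, so we name no figure there. The forecast reads the flat end differently, “the initiator has died”, and gives 38% for Monday's, 36% for Sunday's, 62.5% for Wednesday's and 47% for Friday's, with Wednesday's the best.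

    initiator → 2 initiating radical (k = 0.0132 s⁻¹)
    substrate + initiating radical → capped initiator + first chain carrier (k = 1.49 × 10⁶ L mol⁻¹ s⁻¹)
    reagent + first chain carrier → target + second chain carrier (k = 46200 L mol⁻¹ s⁻¹)
    substrate + second chain carrier → released group + first chain carrier (k = 57300 L mol⁻¹ s⁻¹)
    first chain carrier → ended carrier (k = 11.7 s⁻¹)
    2 second chain carrier → ended chains A (k = 4.00 × 10⁸ L mol⁻¹ s⁻¹)
    2 first chain carrier → ended chains B (k = 8.20 × 10⁶ L mol⁻¹ s⁻¹)
    target ⇌ isomer of the product (K = 0.110, k = 0.0476 s⁻¹)

Wednesday's is best at 62.8%, against 53.5% for Monday's, 54.1% for Sunday's and 54.3% for Friday's. After 6.00 min, Wednesday's has 0.357% of its reagent left and Monday's 15.1%, with initiator at 0.863% of its charge in each. The held share, applied to the reagent Monday's turned over, gives 53.1% against its 53.5%. Applied to a neighbour of Wednesday's charged with 0.014 M of reagent, it gives 25.0%, and that neighbour ends at 25.2%.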